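**Retrosynthetic overview**
1. Target 28 ← E-selective cross metathesis and selective acetylation ← diol 25 ← allyl Grignard addition to the ring methyl ketone 23; the side chain is attached last.
2. 23 ← epoxy iodide/zinc transposition, radical hydrogenation of the ring-fusion alkene, glycol cleavage, Sharpless epoxidation ← hydroazulene dienoate 16.
3. 16 ← vinylcarbenoid from diazo ester 14 + triene 12 by cyclopropanation/Cope rearrangement (formal [4+3]). The strategy rests on this feature: in the seven-membered ring, C8a (quaternary, methyl), C8 (CH2), C7 (CH–OAc) and C6 with its exocyclic CH2 are the three carbons and the ester carbon of a vinyldiazoacetate, laid onto the vinyl group and the methyl-bearing carbon of a 2-methyl-1-vinylcyclopentene.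
4. 12 ← cyclopentene ester 9 ← (S)-carvone by Favorskii ring contraction; the five-membered ring with the side-chain carbon C3 is the contracted carvone ring.
5. Ring order: five-membered ring first, seven-membered ring closed onto it in the key step.

Key step: step 11

Numbering used in the names of 16–28: C1, C2 = CH2 groups of the five-membered ring; C3 carries the side chain; C3a = ring-fusion CH; C4–C8 run round the seven-membered ring (C6 bears the one-carbon branch, C7 the oxygen); C8a = methyl-bearing ring-fusion carbon.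

Assumption: the sense of induction known for Rh2(DOSP)4 with styrene and aryl- or vinyldiazoacetates (S-catalyst giving the 1R,2S- or 1S,2S-type cyclopropane, respectively) is taken to hold for triene 12 and diazo ester 14; on that basis Rh2(S-DOSP)4, dirhodium tetrakis[(S)-N-(4-dodecylbenzenesulfonyl)prolinate], is the catalyst matched to C3. If the C8a epimer forms instead, the R-catalyst is the direct substitute.

**Step 1**
Reactants: 1 (S)-(+)-carvone
Product: 2 (1S,4S,6S)-1-methyl-4-(prop-1-en-2-yl)-7-oxabicyclo[4.1.0]heptan-2-one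
Conditions: 30% H2O2, NaOH (cat.), MeOH, 0 °C to rt
Reagents that add atoms: hydrogen peroxide OO
Why: Weitz–Scheffer nucleophilic epoxidation touches only the enone, and hydroperoxide should add anti to the isopropenyl group to give the trans epoxide.

**Step 2**
Reactants: 2 carvone epoxide
Product: 3 (2R,3S,5S)-2-chloro-3-hydroxy-2-methyl-5-(prop-1-en-2-yl)cyclohexan-1-one
Conditions: LiCl, CF3CO2H, THF, rt
Reagents that add atoms: lithium chloride [Li+].[Cl-]
Why: acid-promoted epoxide opening by chloride at the tertiary α-carbon with inversion should give the α-chloro-β-hydroxy ketone needed for ring contraction.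

**Step 3**
Reactants: 3 chlorohydrin
Product: 4 (2R,3S,5S)-2-chloro-2-methyl-5-(prop-1-en-2-yl)-3-(tetrahydro-2H-pyran-2-yloxy)cyclohexan-1-one (both acetal epimers)
Conditions: 3,4-dihydro-2H-pyran, PPTS (cat.), CH2Cl2, rt
Reagents that add atoms: 3,4-dihydro-2H-pyran C1=COCCC1
Why: acid-catalysed acetal formation masks the β-hydroxyl so that base in the next step cannot reclose the epoxide or cause retro-aldol cleavage.

**Step 4**
Reactants: 4 tetrahydropyranyl ether of the chlorohydrin
Product: 6 methyl (1S,2R,3S,5S)-3-hydroxy-2-methyl-5-(prop-1-en-2-yl)cyclopentane-1-carboxylate, via tetrahydropyranyl ether ester 5 (not isolated)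
Conditions: NaOMe, MeOH, 0 °C to rt; then TsOH·H2O to pH 2–3, rt
Reagents that add atoms: sodium methoxide [Na+].[O-]C
Why: Favorskii rearrangement, in which the C6 enolate displaces the tertiary chloride and methoxide opens the resulting cyclopropanone to the cyclopentane ester, followed by acid methanolysis of the acetal; only the isopropenyl-bearing centre is needed later.

**Step 5**
Reactants: 6 hydroxy ester
Product: 7 methyl (1S,2R,3S,5S)-3-(methanesulfonyloxy)-2-methyl-5-(prop-1-en-2-yl)cyclopentane-1-carboxylate
Conditions: MsCl, Et3N, CH2Cl2, 0 °C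
Reagents that add atoms: methanesulfonyl chloride CS(=O)(=O)Cl
Why: sulfonylation turns the secondary hydroxyl into a leaving group without touching any stereocentre.

**Step 6**
Reactants: 7 mesylate
Product: 9 methyl (5R)-2-methyl-5-(prop-1-en-2-yl)cyclopent-1-ene-1-carboxylate, via cyclopent-2-ene ester 8 (not isolated)
Conditions: DBU, toluene, 110 °C
Reagents that add atoms: none
Why: anti-periplanar E2 elimination of the mesylate with the trans C2–H should give the cyclopent-2-ene, and DBU then moves the double bond into conjugation through the dienolate to the more stable tetrasubstituted enoate, erasing C1–C3 while the isopropenyl-bearing carbon is not acidified.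

**Step 7**
Reactants: 9 conjugated ester
Product: 10 [(5R)-2-methyl-5-(prop-1-en-2-yl)cyclopent-1-en-1-yl]methanol
Conditions: DIBAL-H, CH2Cl2, −78 to 0 °C; aq. potassium sodium tartrate
Reagents that add atoms: none
Why: DIBAL-H reduces the conjugated ester 1,2 to the allylic alcohol.

**Step 8**
Reactants: 10 allylic alcohol
Product: 11 (5R)-2-methyl-5-(prop-1-en-2-yl)cyclopent-1-ene-1-carbaldehyde
Conditions: MnO2, CH2Cl2, rt
Reagents that add atoms: none
Why: MnO2 oxidises allylic alcohols selectively and stops at the aldehyde.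

**Step 9**
Reactants: 11 enal
Product: 12 (3R)-2-ethenyl-1-methyl-3-(prop-1-en-2-yl)cyclopent-1-ene
Conditions: Ph3PCH3Br, KOtBu, THF, 0 °C to rt; pentane work-up (volatile product)
Reagents that add atoms: methyltriphenylphosphonium bromide C[P+](c1ccccc1)(c1ccccc1)c1ccccc1.[Br-]
Why: Wittig methylenation of the enal gives the conjugated vinyl group without affecting the stereocentre.

**Step 10**
Reactants: 13 methyl but-3-enoate
Product: 14 methyl 2-diazobut-3-enoate
Conditions: p-ABSA, DBU, MeCN, 0 °C; cold pentane extraction, used at once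
Reagents that add atoms: 4-acetamidobenzenesulfonyl azide CC(=O)Nc1ccc(cc1)S(=O)(=O)N=[N+]=[N-]
Why: Regitz diazo transfer to the α-carbon of the ester dienolate; the product slowly cyclises to a pyrazole, so it is kept cold and used immediately.

**Step 11**
Reactants: 12 triene; 14 methyl 2-diazobut-3-enoate
Product: 16 methyl (3R,8aR)-8a-methyl-3-(prop-1-en-2-yl)-1,2,3,5,8,8a-hexahydroazulene-6-carboxylate, via cis-divinylcyclopropane 15 (not isolated)
Conditions: Rh2(S-DOSP)4 (1 mol %), pentane, −78 °C to rt, 14 (1.2 equiv) added over 2 h; then toluene, 110 °C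
Reagents that add atoms: none
Why: The rhodium-bound vinylcarbene from 14 adds to the terminal CH=CH2 of the conjugated diene of 12 with its vinyl group cis to the cyclopentenyl group (15), and on heating a boat-shaped [3,3] shift breaks the cyclopropane bond between the carbenoid carbon and the former internal vinyl carbon while the vinyl terminus bonds to the methyl-bearing ring carbon, so that the lasting new bonds are C5–C6 and C8–C8a. The closest known reaction type is the Rh2(DOSP)4-catalysed tandem cyclopropanation/Cope rearrangement (formal [4+3] cycloaddition) of vinyldiazoacetates with 1,3-dienes, including dienes whose far terminus is disubstituted. The seven-membered ring is closed by sigmatropic ring expansion of the cis-divinylcyclopropane and not by a direct cyclisation; strain release pays for the quaternary centre, and heat is needed because the methyl group lies inside the boat. The new stereocentre C8a follows stereospecifically from the cyclopropane configuration, which the chiral catalyst sets at the remote vinyl group, and with the S-catalyst C8 should arrive on the face of C8a opposite the isopropenyl group, which is also the less hindered boat. The step needs site selectivity for the diene terminus over the isolated isopropenyl alkene; conjugation and the low steric demand of the monosubstituted vinyl group should secure it, helped by slow addition of only a small excess of 14.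

**Step 12**
Reactants: 16 hydroazulene diene ester
Product: 17 [(3R,8aR)-8a-methyl-3-(prop-1-en-2-yl)-1,2,3,5,8,8a-hexahydroazulen-6-yl]methanol
Conditions: DIBAL-H, CH2Cl2, −78 °C; aq. potassium sodium tartrate
Reagents that add atoms: none
Why: DIBAL-H reduces the enoate 1,2 at low temperature without moving the skipped diene.

**Step 13**
Reactants: 17 allylic alcohol
Product: 18 [(3R,6S,7S,8aR)-6,7-epoxy-8a-methyl-3-(prop-1-en-2-yl)-1,2,3,5,6,7,8,8a-octahydroazulen-6-yl]methanol (epoxide anti to the 8a-methyl)
Conditions: Ti(OiPr)4 (10 mol %), L-(+)-diethyl tartrate (12 mol %), t-BuOOH, 4 Å MS, CH2Cl2, −20 °C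
Reagents that add atoms: tert-butyl hydroperoxide CC(C)(C)OO
Why: Sharpless asymmetric epoxidation reacts only at the allylic alcohol alkene, and L-(+)-diethyl tartrate should deliver oxygen to the face anti to the 8a-methyl, which the substrate also prefers, setting C6 and C7.

**Step 14**
Reactants: 18 epoxy alcohol
Product: 20 1-[(3S,6S,7S,8aR)-6,7-epoxy-6-(hydroxymethyl)-8a-methyl-1,2,3,5,6,7,8,8a-octahydroazulen-3-yl]ethan-1-one, via glycol 19 (not isolated)
Conditions: K2OsO4·2H2O (2 mol %), NaIO4, 2,6-lutidine, dioxane/H2O, rt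
Reagents that add atoms: sodium periodate [Na+].[O-]I(=O)(=O)=O
Why: Lemieux–Johnson oxidation, in which OsO4 should dihydroxylate the exposed 1,1-disubstituted alkene faster than the trisubstituted ring alkene shielded by the quaternary carbon, and periodate cleaves the glycol to the methyl ketone under buffered conditions.

**Step 15**
Reactants: 20 β,γ-unsaturated methyl ketone
Product: 21 1-[(3S,3aS,6S,7S,8aR)-6,7-epoxy-6-(hydroxymethyl)-8a-methyldecahydroazulen-3-yl]ethan-1-one
Conditions: Mn(dpm)3 (10 mol %), PhSiH3, t-BuOOH, i-PrOH, rt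
Reagents that add atoms: none
Why: hydrogen-atom-transfer hydrogenation puts H on C4 and the tertiary C3a radical should take its hydrogen on the face anti to the 8a-methyl and the C3 acetyl group, giving the trans ring fusion, while the neutral medium spares the epoxide and the α-centre of the ketone.

**Step 16**
Reactants: 21 trans-fused epoxy alcohol
Product: 22 1-[(3S,3aS,6R,7S,8aR)-6,7-epoxy-6-(iodomethyl)-8a-methyldecahydroazulen-3-yl]ethan-1-one
Conditions: I2, PPh3, imidazole, CH2Cl2, 0 °C to rt
Reagents that add atoms: iodine II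
Why: Appel-type iodination of the primary alcohol under nearly neutral conditions leaves the epoxide and the ketone untouched.

**Step 17**
Reactants: 22 epoxy iodide
Product: 23 1-[(3S,3aS,7S,8aR)-7-hydroxy-8a-methyl-6-methylidenedecahydroazulen-3-yl]ethan-1-one
Conditions: activated Zn dust, EtOH, 78 °C; aq. NH4Cl
Reagents that add atoms: none
Why: zinc inserts into the C–I bond and β-elimination opens the epoxide, giving the exocyclic methylene and the C7 alcohol with the C7–O bond and its configuration retained.

**Step 18**
Reactants: 23 methyl ketone; 24 allylmagnesium bromide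
Product: 25 (2S)-2-[(3S,3aS,7S,8aR)-7-hydroxy-8a-methyl-6-methylidenedecahydroazulen-3-yl]pent-4-en-2-ol
Conditions: 24 (3.5 equiv), THF, −78 °C; aq. NH4Cl
Reagents that add atoms: none
Why: Grignard addition after deprotonation of the C7 hydroxyl by the first equivalent, with Felkin–Anh attack anti to the ring-fusion carbon C3a and past the C3 hydrogen expected to give the (S) carbinol, as 20-oxo steroids give (20S) carbinols; the fast addition at low temperature should outrun enolisation.

**Step 19**
Reactants: 25 diol
Product: 26 (3S,3aS,7S,8aR)-3-[(2S)-2-hydroxypent-4-en-2-yl]-8a-methyl-6-methylidenedecahydroazulen-7-yl acetate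
Conditions: Ac2O, pyridine, DMAP (cat.), CH2Cl2, 0 °C
Reagents that add atoms: acetic anhydride CC(=O)OC(C)=O
Why: the secondary allylic alcohol is acylated while the hindered tertiary alcohol does not react under these conditions.

**Step 20**
Reactants: 26 monoacetate; 27 2-methylbut-3-en-2-ol
Product: 28 (3S,3aS,7S,8aR)-3-[(2S,4E)-2,6-dihydroxy-6-methylhept-4-en-2-yl]-8a-methyl-6-methylidenedecahydroazulen-7-yl acetate (CNP0290154.1)
Conditions: second-generation Hoveyda–Grubbs catalyst (5 mol %), 27 (10 equiv), CH2Cl2, 40 °C
Reagents that add atoms: none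
Why: olefin cross metathesis of the terminal allyl group with the tertiary allylic alcohol should give the E alkene, while the 1,1-disubstituted exocyclic methylene next to the acetate stays inert.

**Compound list**
1 | (S)-(+)-carvone | CC(=C)[C@H]1CC=C(C)C(=O)C1 | starting material
2 | (1S,4S,6S)-1-methyl-4-(prop-1-en-2-yl)-7-oxabicyclo[4.1.0]heptan-2-one | CC(=C)[C@H]1C[C@@H]2O[C@]2(C)C(=O)C1 | intermediate
3 | (2R,3S,5S)-2-chloro-3-hydroxy-2-methyl-5-(prop-1-en-2-yl)cyclohexan-1-one | CC(=C)[C@H]1C[C@H](O)[C@@](C)(Cl)C(=O)C1 | intermediate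
4 | (2R,3S,5S)-2-chloro-2-methyl-5-(prop-1-en-2-yl)-3-(tetrahydro-2H-pyran-2-yloxy)cyclohexan-1-one (acetal epimers) | CC(=C)[C@H]1C[C@H](OC2CCCCO2)[C@@](C)(Cl)C(=O)C1 | intermediate
5 | methyl (1S,2R,3S,5S)-2-methyl-5-(prop-1-en-2-yl)-3-(tetrahydro-2H-pyran-2-yloxy)cyclopentane-1-carboxylate | COC(=O)[C@@H]1[C@@H](C)[C@@H](OC2CCCCO2)C[C@@H]1C(C)=C | intermediate (not isolated)
6 | methyl (1S,2R,3S,5S)-3-hydroxy-2-methyl-5-(prop-1-en-2-yl)cyclopentane-1-carboxylate | COC(=O)[C@@H]1[C@@H](C)[C@@H](O)C[C@@H]1C(C)=C | intermediate
7 | methyl (1S,2R,3S,5S)-3-(methanesulfonyloxy)-2-methyl-5-(prop-1-en-2-yl)cyclopentane-1-carboxylate | COC(=O)[C@@H]1[C@@H](C)[C@@H](OS(C)(=O)=O)C[C@@H]1C(C)=C | intermediate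
8 | methyl (1S,5S)-2-methyl-5-(prop-1-en-2-yl)cyclopent-2-ene-1-carboxylate | COC(=O)[C@@H]1C(C)=CC[C@@H]1C(C)=C | intermediate (not isolated)
9 | methyl (5R)-2-methyl-5-(prop-1-en-2-yl)cyclopent-1-ene-1-carboxylate | COC(=O)C1=C(C)CC[C@@H]1C(C)=C | intermediate
10 | [(5R)-2-methyl-5-(prop-1-en-2-yl)cyclopent-1-en-1-yl]methanol | OCC1=C(C)CC[C@@H]1C(C)=C | intermediate
11 | (5R)-2-methyl-5-(prop-1-en-2-yl)cyclopent-1-ene-1-carbaldehyde | O=CC1=C(C)CC[C@@H]1C(C)=C | intermediate
12 | (3R)-2-ethenyl-1-methyl-3-(prop-1-en-2-yl)cyclopent-1-ene | C=CC1=C(C)CC[C@@H]1C(C)=C | intermediate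
13 | methyl but-3-enoate | C=CCC(=O)OC | starting material
14 | methyl 2-diazobut-3-enoate | C=CC(=[N+]=[N-])C(=O)OC | intermediate
15 | methyl (1S,2S)-1-ethenyl-2-[(5R)-2-methyl-5-(prop-1-en-2-yl)cyclopent-1-en-1-yl]cyclopropane-1-carboxylate | COC(=O)[C@]1(C=C)C[C@H]1C2=C(C)CC[C@@H]2C(C)=C | intermediate (not isolated)
16 | methyl (3R,8aR)-8a-methyl-3-(prop-1-en-2-yl)-1,2,3,5,8,8a-hexahydroazulene-6-carboxylate | COC(=O)C1=CC[C@@]2(C)CC[C@H](C(C)=C)C2=CC1 | intermediate
17 | [(3R,8aR)-8a-methyl-3-(prop-1-en-2-yl)-1,2,3,5,8,8a-hexahydroazulen-6-yl]methanol | OCC1=CC[C@@]2(C)CC[C@H](C(C)=C)C2=CC1 | intermediate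
18 | [(3R,6S,7S,8aR)-6,7-epoxy-8a-methyl-3-(prop-1-en-2-yl)-1,2,3,5,6,7,8,8a-octahydroazulen-6-yl]methanol | OC[C@@]12CC=C3[C@@H](C(C)=C)CC[C@]3(C)C[C@@H]1O2 | intermediate
19 | 1,2-diol from dihydroxylation of the isopropenyl group of 18 (both carbinol epimers) | OC[C@@]12CC=C3[C@@H](C(C)(O)CO)CC[C@]3(C)C[C@@H]1O2 | intermediate (not isolated)
20 | 1-[(3S,6S,7S,8aR)-6,7-epoxy-6-(hydroxymethyl)-8a-methyl-1,2,3,5,6,7,8,8a-octahydroazulen-3-yl]ethan-1-one | OC[C@@]12CC=C3[C@@H](C(C)=O)CC[C@]3(C)C[C@@H]1O2 | intermediate
21 | 1-[(3S,3aS,6S,7S,8aR)-6,7-epoxy-6-(hydroxymethyl)-8a-methyldecahydroazulen-3-yl]ethan-1-one | OC[C@@]12CC[C@H]3[C@@H](C(C)=O)CC[C@]3(C)C[C@@H]1O2 | intermediate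
22 | 1-[(3S,3aS,6R,7S,8aR)-6,7-epoxy-6-(iodomethyl)-8a-methyldecahydroazulen-3-yl]ethan-1-one | IC[C@@]12CC[C@H]3[C@@H](C(C)=O)CC[C@]3(C)C[C@@H]1O2 | intermediate
23 | 1-[(3S,3aS,7S,8aR)-7-hydroxy-8a-methyl-6-methylidenedecahydroazulen-3-yl]ethan-1-one | C=C1CC[C@H]2[C@@H](C(C)=O)CC[C@]2(C)C[C@@H]1O | intermediate
24 | allylmagnesium bromide | C=CC[Mg]Br | starting material
25 | (2S)-2-[(3S,3aS,7S,8aR)-7-hydroxy-8a-methyl-6-methylidenedecahydroazulen-3-yl]pent-4-en-2-ol | C=C1CC[C@H]2[C@@H]([C@@](C)(O)CC=C)CC[C@]2(C)C[C@@H]1O | intermediate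
26 | (3S,3aS,7S,8aR)-3-[(2S)-2-hydroxypent-4-en-2-yl]-8a-methyl-6-methylidenedecahydroazulen-7-yl acetate | C=C1CC[C@H]2[C@@H]([C@@](C)(O)CC=C)CC[C@]2(C)C[C@@H]1OC(C)=O | intermediate
27 | 2-methylbut-3-en-2-ol | C=CC(C)(C)O | starting material
28 | (3S,3aS,7S,8aR)-3-[(2S,4E)-2,6-dihydroxy-6-methylhept-4-en-2-yl]-8a-methyl-6-methylidenedecahydroazulen-7-yl acetate (CNP0290154.1) | C=C1CC[C@H]2[C@@H]([C@@](C)(O)C/C=C/C(C)(C)O)CC[C@]2(C)C[C@@H]1OC(C)=O | target

**Step count**
Total steps: 20. Longest linear sequence: 19 steps (steps 1–9 and 11–20, from (S)-carvone); step 10 is a one-step side branch.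

**Steps most likely to fail and fallbacks**

Step 11. What may go wrong: carbene transfer to the isolated isopropenyl alkene (and to the alkenes of the product) competes with cyclopropanation of the diene terminus, so material is lost before the Cope rearrangement. The fallback removes the competing alkene beforehand by carrying the side chain as a protected 1,2-diol. It sets out from ester 9: OsO4 (cat.)/NMO should dihydroxylate only the isopropenyl group, since the tetrasubstituted enoate is electron-poor and hindered, to give the diol ester F1 (both carbinol epimers, of no consequence). Et3SiOTf/2,6-lutidine gives the bis(triethylsilyl) ether F2, and DIBAL-H, MnO2 and Ph3P=CH2 as in steps 7–9 lead through the allylic alcohol F3 and the enal F4 to the diene F5. The same Rh2(S-DOSP)4 reaction with 14 gives the cyclopropane F6 and, on heating, the hydroazulene ester F7. DIBAL-H then gives the allylic alcohol F8 and Sharpless epoxidation the epoxy alcohol F9. Bu4NF removes both silyl groups and the route is rejoined at diol 19, which is cleaved with NaIO4 alone to 20. This also takes the OsO4 site-selectivity question out of step 14.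

Step 15. What may go wrong: the β,γ-unsaturated methyl ketone slips into conjugation or loses its configuration at C3 before or during the radical reduction, or hydrogen is delivered to the wrong face and the cis-fused isomer forms. The fallback sets the ring fusion before the ketone exists. It sets out from 19, isolated by running step 14 with OsO4/NMO and no periodate; the hydrogen-atom-transfer reduction (Mn(dpm)3, PhSiH3) on this diol gives the saturated triol F10, in which C3 cannot epimerise, and NaIO4 then cleaves the glycol to rejoin the route at 21. If the face of hydrogen delivery is still wrong, the epimers are separated at 21.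

Step 18. What may go wrong: poor facial selectivity in the addition to the methyl ketone, since allylmagnesium halides react very fast and can ignore the Felkin–Anh bias, together with enolisation and loss of the C3 configuration. The fallback replaces substrate control by catalyst control under non-basic conditions. It sets out from 23: Ac2O/pyridine gives the acetoxy ketone F11, and titanium–BINOL-catalysed allylation with tetraallylstannane (Ti(OiPr)4, the BINOL enantiomer matched to the (S) carbinol, i-PrOH, CH2Cl2) gives the homoallylic tertiary alcohol directly as monoacetate 26, where the route is rejoined before step 20.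

**Further compounds**
F1 | step 11 | methyl (5S)-5-(1,2-dihydroxypropan-2-yl)-2-methylcyclopent-1-ene-1-carboxylate (carbinol epimers) | COC(=O)C1=C(C)CC[C@@H]1C(C)(O)CO
F2 | step 11 | bis(triethylsilyl) ether of F1 | COC(=O)C1=C(C)CC[C@@H]1C(C)(O[Si](CC)(CC)CC)CO[Si](CC)(CC)CC
F3 | step 11 | allylic alcohol from F2 | OCC1=C(C)CC[C@@H]1C(C)(O[Si](CC)(CC)CC)CO[Si](CC)(CC)CC
F4 | step 11 | enal from F3 | O=CC1=C(C)CC[C@@H]1C(C)(O[Si](CC)(CC)CC)CO[Si](CC)(CC)CC
F5 | step 11 | 1-methyl-2-vinylcyclopentene carrying the bis(triethylsilyloxy)propan-2-yl group | C=CC1=C(C)CC[C@@H]1C(C)(O[Si](CC)(CC)CC)CO[Si](CC)(CC)CC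
F6 | step 11 | cis-divinylcyclopropane from F5 and 14 | COC(=O)[C@]1(C=C)C[C@H]1C2=C(C)CC[C@@H]2C(C)(O[Si](CC)(CC)CC)CO[Si](CC)(CC)CC
F7 | step 11 | hydroazulene diene ester carrying the bis(triethylsilyloxy)propan-2-yl group | COC(=O)C1=CC[C@@]2(C)CC[C@H](C(C)(O[Si](CC)(CC)CC)CO[Si](CC)(CC)CC)C2=CC1
F8 | step 11 | allylic alcohol from F7 | OCC1=CC[C@@]2(C)CC[C@H](C(C)(O[Si](CC)(CC)CC)CO[Si](CC)(CC)CC)C2=CC1
F9 | step 11 | 6,7-epoxy alcohol from F8 (epoxide anti to the 8a-methyl) | OC[C@@]12CC=C3[C@@H](C(C)(O[Si](CC)(CC)CC)CO[Si](CC)(CC)CC)CC[C@]3(C)C[C@@H]1O2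
F10 | step 15 | trans-fused saturated epoxy triol from 19 | OC[C@@]12CC[C@H]3[C@@H](C(C)(O)CO)CC[C@]3(C)C[C@@H]1O2
F11 | step 18 | (3S,3aS,7S,8aR)-3-acetyl-8a-methyl-6-methylidenedecahydroazulen-7-yl acetate | C=C1CC[C@H]2[C@@H](C(C)=O)CC[C@]2(C)C[C@@H]1OC(C)=O
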